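**Retrosynthetic overview**

- The route rests on ring A (C4a, C5, C6, C7, C8, C8a, chroman-4-one numbering): it is an acylphloroglucinol whose O5, O7 and O1 are the carbonyl oxygens of a folded tetraketide chain.
- Ring A is opened at C4a–C5: an α-oxoketene at C5, released thermally from a tert-butyl β-keto ester, acylates the enol-ether carbon C4a of a (2S,3R)-2,3-dimethyl-2,3-dihydropyran-4-one in which O1 is already the ring oxygen.
- The precursor 21 comes from β-keto ester 17 and (E)-oct-2-enal (iminium-catalysed Michael addition sets the side-chain centre, then oxidation and allylation). 17 comes from acid 13 by malonate homologation.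
- 13 comes from a 3,5-diketo ester made from the dianion of allyl 2-prenylacetoacetate and an Evans-syn Weinreb amide, which carries C2 and C3.
- Ring order: the heterocyclic ring first (cyclodehydration, step 6), then benzene ring A (step 12); 7-O-methylation and allyl ester cleavage finish the route.

Key step: step 12

Assumption: the carbons that become C6 and C8 are enolisable and are carried as epimer/tautomer mixtures from 9 to 21; both become sp2 in step 12, so only C2, C3 and the side-chain carbon have to be set.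

**Route**

Step 1
Reactants: 1 (R)-4-benzyl-3-propionyloxazolidin-2-one; 2 acetaldehyde
Product: 4 (R)-4-benzyl-3-[(2R,3S)-3-hydroxy-2-methylbutanoyl]oxazolidin-2-one, via boron enolate 3 (not isolated)
Conditions: n-Bu2BOTf, i-Pr2NEt, CH2Cl2, 0 °C; then 2, −78 to 0 °C; H2O2, MeOH, pH 7 buffer
Reagents that add atoms: none
Why: Evans syn-aldol reaction, in which the Z-boron enolate reacts through a closed Zimmerman–Traxler chair and the (R)-benzyl auxiliary directs the aldehyde to one enolate face, setting the (2R,3S)-syn pair that becomes C3 and C2 of the chromanone.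

Step 2
Reactants: 4 (R)-4-benzyl-3-[(2R,3S)-3-hydroxy-2-methylbutanoyl]oxazolidin-2-one
Product: 5 (2R,3S)-3-hydroxy-N-methoxy-N,2-dimethylbutanamide
Conditions: MeNH(OMe)·HCl, AlMe3, CH2Cl2, −10 to 0 °C; aq. HCl work-up
Reagents that add atoms: N,O-dimethylhydroxylamine hydrochloride, CNOC.Cl
Why: Aluminium-amide transamination of the β-hydroxy imide (Weinreb amide formation) cleaves the exocyclic acyl bond without touching either stereocentre and gives an acyl donor that stops at the ketone stage.

Step 3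
Reactants: 5 (2R,3S)-3-hydroxy-N-methoxy-N,2-dimethylbutanamide
Product: 6 (2R,3S)-3-[(tert-butyldimethylsilyl)oxy]-N-methoxy-N,2-dimethylbutanamide
Conditions: TBSCl, imidazole, DMF, rt
Reagents that add atoms: tert-butyldimethylsilyl chloride, CC(C)(C)[Si](C)(C)Cl
Why: Imidazole-promoted silylation of the secondary alcohol blocks alkoxide formation and retro-aldol cleavage in the strongly basic acylation that follows.

Step 4
Reactants: 7 allyl acetoacetate; 8 prenyl bromide (1-bromo-3-methylbut-2-ene)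
Product: 9 allyl 2-acetyl-5-methylhex-4-enoate (racemic)
Conditions: K2CO3, acetone, reflux (7 in slight excess)
Reagents that add atoms: none
Why: C-Alkylation of the acetoacetate enolate by the primary allylic bromide (SN2) places the prenyl group on the carbon that becomes C8.

Step 5
Reactants: 9 allyl 2-acetyl-5-methylhex-4-enoate; 6 (2R,3S)-3-[(tert-butyldimethylsilyl)oxy]-N-methoxy-N,2-dimethylbutanamide
Product: 11 allyl (6R,7S)-7-[(tert-butyldimethylsilyl)oxy]-6-methyl-2-(3-methylbut-2-en-1-yl)-3,5-dioxooctanoate (C2 epimers), via dianion 10 (not isolated)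
Conditions: 9 (2.2 equiv), NaH, THF, 0 °C; n-BuLi, 0 °C; then 6, −78 to 0 °C; aq. NH4Cl
Reagents that add atoms: none
Why: Claisen-type acylation of a Weiler dianion, whose terminal carbanion attacks the Weinreb amide to give a chelated tetrahedral adduct that collapses only on work-up, so the 3,5-diketo ester forms without over-addition and with the stereocentres of 6 intact.

Step 6
Reactants: 11 allyl (6R,7S)-7-[(tert-butyldimethylsilyl)oxy]-6-methyl-2-(3-methylbut-2-en-1-yl)-3,5-dioxooctanoate
Product: 12 allyl 2-[(2S,3R)-2,3-dimethyl-4-oxo-3,4-dihydro-2H-pyran-6-yl]-5-methylhex-4-enoate (epimers at the side-chain carbon)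
Conditions: aq. HF (48%), MeCN, 0 °C to rt
Reagents that add atoms: none
Why: Desilylation frees the C7 hydroxyl, which closes on the C3 ketone as the only possible six-membered hemiketal and loses water (cyclodehydration) to the vinylogous ester, fixing O1 and carrying the syn pair into the cis-2,3-dimethyl ring under acidic, non-enolising conditions.

Step 7
Reactants: 12 allyl 2-[(2S,3R)-2,3-dimethyl-4-oxo-3,4-dihydro-2H-pyran-6-yl]-5-methylhex-4-enoate
Product: 13 2-[(2S,3R)-2,3-dimethyl-4-oxo-3,4-dihydro-2H-pyran-6-yl]-5-methylhex-4-enoic acid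
Conditions: Pd(PPh3)4 (5 mol%), PhNHMe, THF, 0 °C; acid used at once
Reagents that add atoms: none
Why: Tsuji–Trost-type deallylation, in which zerovalent palladium ionises the allyl ester and the weakly basic N-methylaniline captures the allyl fragment, releases the acid under near-neutral conditions at low temperature.

Step 8
Reactants: 13 2-[(2S,3R)-2,3-dimethyl-4-oxo-3,4-dihydro-2H-pyran-6-yl]-5-methylhex-4-enoic acid; 14 mono-tert-butyl malonate
Product: 17 tert-butyl 4-[(2S,3R)-2,3-dimethyl-4-oxo-3,4-dihydro-2H-pyran-6-yl]-7-methyl-3-oxooct-6-enoate, via acyl imidazolide 15 (not isolated), via magnesium malonate 16 (not isolated)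
Conditions: 13, CDI, THF, 0 °C to rt; 14, Mg(OEt)2, THF (separate flask); combine, rt to 40 °C; cold 1 M HCl
Reagents that add atoms: none
Why: Masamune–Brooks homologation, in which the acyl imidazolide is C-acylated by the magnesium enolate of the malonate half-ester and the adduct decarboxylates on acidification to the tert-butyl β-keto ester.

Step 9
Reactants: 17 tert-butyl 4-[(2S,3R)-2,3-dimethyl-4-oxo-3,4-dihydro-2H-pyran-6-yl]-7-methyl-3-oxooct-6-enoate; 18 (E)-oct-2-enal
Product: 19 tert-butyl 4-[(2S,3R)-2,3-dimethyl-4-oxo-3,4-dihydro-2H-pyran-6-yl]-7-methyl-3-oxo-2-[(3R)-1-oxooctan-3-yl]oct-6-enoate (epimers at C2 and C4)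
Conditions: (S)-2-[diphenyl(trimethylsilyloxy)methyl]pyrrolidine (10 mol%), PhCO2H (10 mol%), toluene, 0 °C to rt
Reagents that add atoms: none
Why: Iminium-catalysed Michael addition, in which the less hindered and more acidic C2 methylene of the β-keto ester adds to the Re face of C3 of the (E)-iminium ion of 18, anti to the diphenyl(silyloxy)methyl group of the (S)-catalyst, and so sets the side-chain centre as R.

Step 10
Reactants: 19 tert-butyl 4-[(2S,3R)-2,3-dimethyl-4-oxo-3,4-dihydro-2H-pyran-6-yl]-7-methyl-3-oxo-2-[(3R)-1-oxooctan-3-yl]oct-6-enoate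
Product: 20 (3R)-3-{1-(tert-butoxy)-4-[(2S,3R)-2,3-dimethyl-4-oxo-3,4-dihydro-2H-pyran-6-yl]-7-methyl-1,3-dioxooct-6-en-2-yl}octanoic acid
Conditions: NaClO2, NaH2PO4, 2-methylbut-2-ene (large excess), t-BuOH/H2O, 0 °C
Reagents that add atoms: sodium chlorite, [Na+].[O-]Cl=O
Why: Pinnick oxidation converts the aldehyde into the acid without touching ketones or alkenes, and the excess alkene scavenger intercepts HOCl before it can chlorinate the prenyl group or the active methine.

Step 11
Reactants: 20 (3R)-3-{1-(tert-butoxy)-4-[(2S,3R)-2,3-dimethyl-4-oxo-3,4-dihydro-2H-pyran-6-yl]-7-methyl-1,3-dioxooct-6-en-2-yl}octanoic acid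
Product: 21 tert-butyl 2-[(3R)-1-(allyloxy)-1-oxooctan-3-yl]-4-[(2S,3R)-2,3-dimethyl-4-oxo-3,4-dihydro-2H-pyran-6-yl]-7-methyl-3-oxooct-6-enoate (epimers at C2 and C4)
Conditions: allyl bromide, KHCO3, DMF, rt
Reagents that add atoms: allyl bromide, C=CCBr
Why: SN2 O-alkylation of the carboxylate, with hydrogen carbonate too weak a base to deprotonate the α-substituted β-keto ester, so C-allylation and C3 epimerisation are avoided.

Step 12
Reactants: 21 tert-butyl 2-[(3R)-1-(allyloxy)-1-oxooctan-3-yl]-4-[(2S,3R)-2,3-dimethyl-4-oxo-3,4-dihydro-2H-pyran-6-yl]-7-methyl-3-oxooct-6-enoate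
Product: 23 allyl (3R)-3-[(2S,3R)-5,7-dihydroxy-2,3-dimethyl-8-(3-methylbut-2-en-1-yl)-4-oxochroman-6-yl]octanoate, via acylketene 22 (not isolated)
Conditions: PhMe (0.005 M), 110 °C, Ar sparge
Reagents that add atoms: none
Why: Proposed new method: the tert-butyl β-keto ester loses t-BuOH through its enol (as in thermal transacetoacetylation) to give α-oxoketene 22, whose ketene carbon (future C5) lies six atoms from the enol-ether carbon C4a of the dihydropyranone; enolisation of the C7 ketone toward C8 turns 22 into a hydroxy-dienylketene that closes by thermal 6π-electrocyclisation (equally a 6-exo C-acylation of the vinylogous-ester α-carbon by the ketene), and the cyclohexadienone tautomerises to the phenol, forming the C4a–C5 bond and ring A. The closest known reactions are the thermal generation of acylketenes from tert-butyl β-keto esters or dioxinones with biomimetic aromatisation and the 6π-closure of dienylketenes to phenols; a dihydropyranone C=C as the terminal partner has no direct precedent. No stereocentre is formed: C6 and C8 of the epimer mixture become sp2, and the neutral conditions leave the base-labile cis C2/C3 pair and the side-chain centre untouched. Regiochemistry is fixed by the substrate, since O1 is already the pyran oxygen, C4a is the only nucleophilic carbon within six-ring reach of the ketene, and no hydroxyl or enol oxygen can reach the ketene carbon through a five- or six-membered transition state, so the pyrone-forming O-acylation of free triketo-ketenes cannot occur. High dilution and removal of t-BuOH are needed so that ring closure outruns ketene dimerisation and recapture by the alcohol.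

Step 13
Reactants: 23 allyl (3R)-3-[(2S,3R)-5,7-dihydroxy-2,3-dimethyl-8-(3-methylbut-2-en-1-yl)-4-oxochroman-6-yl]octanoate
Product: 24 allyl (3R)-3-[(2S,3R)-5-hydroxy-7-methoxy-2,3-dimethyl-8-(3-methylbut-2-en-1-yl)-4-oxochroman-6-yl]octanoate
Conditions: TMSCHN2, MeOH/PhMe (1:4), 0 °C to rt
Reagents that add atoms: (trimethylsilyl)diazomethane, C[Si](C)(C)C=[N+]=[N-]
Why: Diazomethane-type O-methylation takes the acidic, non-chelated 7-hydroxyl (para to the carbonyl), while the 5-hydroxyl is locked in a hydrogen bond to C4=O and no base is present to epimerise C3.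

Step 14
Reactants: 24 allyl (3R)-3-[(2S,3R)-5-hydroxy-7-methoxy-2,3-dimethyl-8-(3-methylbut-2-en-1-yl)-4-oxochroman-6-yl]octanoate
Product: 25 (3R)-3-[(2S,3R)-5-hydroxy-7-methoxy-2,3-dimethyl-8-(3-methylbut-2-en-1-yl)-4-oxochroman-6-yl]octanoic acid (CNP0217102.1)
Conditions: Pd(PPh3)4 (5 mol%), PhNHMe, THF, rt
Reagents that add atoms: none
Why: Tsuji–Trost deallylation with zerovalent palladium and the weakly basic N-methylaniline as allyl acceptor frees the acid under conditions that spare the prenyl group and the cis-2,3-dimethyl pair.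

**Compound list**

1 | (R)-4-benzyl-3-propionyloxazolidin-2-one | CCC(=O)N1[C@H](Cc2ccccc2)COC1=O | starting material
2 | acetaldehyde | CC=O | starting material
3 | (Z)-dibutylboron enolate of 1 | C/C=C(\OB(CCCC)CCCC)N1[C@H](Cc2ccccc2)COC1=O | intermediate (not isolated)
4 | (R)-4-benzyl-3-[(2R,3S)-3-hydroxy-2-methylbutanoyl]oxazolidin-2-one | O=C1OC[C@@H](Cc2ccccc2)N1C(=O)[C@H](C)[C@H](C)O | intermediate
5 | (2R,3S)-3-hydroxy-N-methoxy-N,2-dimethylbutanamide | CON(C)C(=O)[C@H](C)[C@H](C)O | intermediate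
6 | (2R,3S)-3-[(tert-butyldimethylsilyl)oxy]-N-methoxy-N,2-dimethylbutanamide | CON(C)C(=O)[C@H](C)[C@H](C)O[Si](C)(C)C(C)(C)C | intermediate
7 | allyl acetoacetate | CC(=O)CC(=O)OCC=C | starting material
8 | prenyl bromide (1-bromo-3-methylbut-2-ene) | CC(C)=CCBr | starting material
9 | allyl 2-acetyl-5-methylhex-4-enoate | CC(=O)C(CC=C(C)C)C(=O)OCC=C | intermediate
10 | sodium lithium dianion (bis-enolate) of 9 | C=C([O-])C(CC=C(C)C)=C([O-])OCC=C.[Na+].[Li+] | intermediate (not isolated)
11 | allyl (6R,7S)-7-[(tert-butyldimethylsilyl)oxy]-6-methyl-2-(3-methylbut-2-en-1-yl)-3,5-dioxooctanoate | C=CCOC(=O)C(CC=C(C)C)C(=O)CC(=O)[C@H](C)[C@H](C)O[Si](C)(C)C(C)(C)C | intermediate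
12 | allyl 2-[(2S,3R)-2,3-dimethyl-4-oxo-3,4-dihydro-2H-pyran-6-yl]-5-methylhex-4-enoate | C=CCOC(=O)C(CC=C(C)C)C1=CC(=O)[C@H](C)[C@H](C)O1 | intermediate
13 | 2-[(2S,3R)-2,3-dimethyl-4-oxo-3,4-dihydro-2H-pyran-6-yl]-5-methylhex-4-enoic acid | OC(=O)C(CC=C(C)C)C1=CC(=O)[C@H](C)[C@H](C)O1 | intermediate
14 | mono-tert-butyl malonate | CC(C)(C)OC(=O)CC(=O)O | starting material
15 | 1-imidazolide of acid 13 | O=C(C(CC=C(C)C)C1=CC(=O)[C@H](C)[C@H](C)O1)n1ccnc1 | intermediate (not isolated)
16 | magnesium bis(3-tert-butoxy-3-oxopropanoate) | [Mg+2].[O-]C(=O)CC(=O)OC(C)(C)C.[O-]C(=O)CC(=O)OC(C)(C)C | intermediate (not isolated)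
17 | tert-butyl 4-[(2S,3R)-2,3-dimethyl-4-oxo-3,4-dihydro-2H-pyran-6-yl]-7-methyl-3-oxooct-6-enoate | CC(C)(C)OC(=O)CC(=O)C(CC=C(C)C)C1=CC(=O)[C@H](C)[C@H](C)O1 | intermediate
18 | (E)-oct-2-enal | CCCCC/C=C/C=O | starting material
19 | tert-butyl 4-[(2S,3R)-2,3-dimethyl-4-oxo-3,4-dihydro-2H-pyran-6-yl]-7-methyl-3-oxo-2-[(3R)-1-oxooctan-3-yl]oct-6-enoate | CCCCC[C@H](CC=O)C(C(=O)OC(C)(C)C)C(=O)C(CC=C(C)C)C1=CC(=O)[C@H](C)[C@H](C)O1 | intermediate
20 | (3R)-3-{1-(tert-butoxy)-4-[(2S,3R)-2,3-dimethyl-4-oxo-3,4-dihydro-2H-pyran-6-yl]-7-methyl-1,3-dioxooct-6-en-2-yl}octanoic acid | CCCCC[C@H](CC(=O)O)C(C(=O)OC(C)(C)C)C(=O)C(CC=C(C)C)C1=CC(=O)[C@H](C)[C@H](C)O1 | intermediate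
21 | tert-butyl 2-[(3R)-1-(allyloxy)-1-oxooctan-3-yl]-4-[(2S,3R)-2,3-dimethyl-4-oxo-3,4-dihydro-2H-pyran-6-yl]-7-methyl-3-oxooct-6-enoate | CCCCC[C@H](CC(=O)OCC=C)C(C(=O)OC(C)(C)C)C(=O)C(CC=C(C)C)C1=CC(=O)[C@H](C)[C@H](C)O1 | intermediate (key-step precursor)
22 | α-oxoketene from 21 (loss of t-BuOH) | CCCCC[C@H](CC(=O)OCC=C)C(=C=O)C(=O)C(CC=C(C)C)C1=CC(=O)[C@H](C)[C@H](C)O1 | intermediate (not isolated)
23 | allyl (3R)-3-[(2S,3R)-5,7-dihydroxy-2,3-dimethyl-8-(3-methylbut-2-en-1-yl)-4-oxochroman-6-yl]octanoate | CCCCC[C@H](CC(=O)OCC=C)c1c(O)c2c(c(CC=C(C)C)c1O)O[C@@H](C)[C@@H](C)C2=O | intermediate (key-step product)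
24 | allyl (3R)-3-[(2S,3R)-5-hydroxy-7-methoxy-2,3-dimethyl-8-(3-methylbut-2-en-1-yl)-4-oxochroman-6-yl]octanoate | CCCCC[C@H](CC(=O)OCC=C)c1c(O)c2c(c(CC=C(C)C)c1OC)O[C@@H](C)[C@@H](C)C2=O | intermediate
25 | (3R)-3-[(2S,3R)-5-hydroxy-7-methoxy-2,3-dimethyl-8-(3-methylbut-2-en-1-yl)-4-oxochroman-6-yl]octanoic acid | CCCCC[C@H](CC(=O)O)c1c(O)c2c(c(CC=C(C)C)c1OC)O[C@@H](C)[C@@H](C)C2=O | target

**Step count and risks**

Total step count: 14. Longest linear sequence: 13 steps (1, 2, 3, 5–14, from compound 1).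

Steps most likely to fail:

1. Step 12 (proposed new method). The ketene may be consumed by dimerisation or by re-addition of tert-butanol before C4a attacks, the dienylketene may fail to close onto the electron-poor enol-ether double bond, and the new 7-hydroxyl may transesterify the allyl ester (lactonisation).
Fallback (known chemistry, ring A taken from an arene): it sets out from 8 and 18 and returns at 24. 1,3-Dimethoxybenzene is lithiated between the methoxy groups (n-BuLi, THF) and alkylated with 8 to 1,3-dimethoxy-2-(3-methylbut-2-en-1-yl)benzene F1. Iridium-catalysed C–H borylation at the only unhindered position ([Ir(cod)OMe]2, 4,4′-di-tert-butyl-2,2′-bipyridine, B2pin2) and oxidation (H2O2, NaOH) should give 3,5-dimethoxy-4-(3-methylbut-2-en-1-yl)phenol F2. Friedel–Crafts alkylation/hemiacetalisation of F2 with 18 under the (S)-catalyst of step 9 (both ortho positions are equivalent, same facial sense) gives (4R)-5,7-dimethoxy-6-(3-methylbut-2-en-1-yl)-4-pentylchroman-2-ol F3, which PCC oxidises to the dihydrocoumarin (4R)-5,7-dimethoxy-6-(3-methylbut-2-en-1-yl)-4-pentylchroman-2-one F4. Friedel–Crafts acylation at the one free ring position (tigloyl chloride, SnCl4, CH2Cl2, −78 °C) gives the 8-[(E)-2-methylbut-2-enoyl] ketone F5. BCl3 (−78 °C) cleaves only the methyl ether ortho to the ketone, giving the 7-hydroxy ketone F6. Quinidine-catalysed intramolecular oxa-Michael addition of the ortho-tigloylphenol with kinetic protonation, a known entry to cis-2,3-dimethylchromanones, is expected to give the (2S,3R) tricyclic lactone F7 (the lactone of acid 25 through its 5-hydroxyl). Opening of this aryl lactone with allyl alcohol and catalytic DMAP gives 24, and step 14 follows.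

2. Step 9. The hindered, strongly enolised donor may add slowly or through its other acidic carbon (the future C8), the adduct may close reversibly onto its own aldehyde, and facial control may erode.
Fallback (stereocentre set on a simple malonate, then convergent coupling): it sets out from 14 and 18 and returns at 21. 14 is esterified with 2-(trimethylsilyl)ethanol (DCC, DMAP) to tert-butyl 2-(trimethylsilyl)ethyl malonate F8. The same (S)-catalyst adds F8 to 18 to give 1-tert-butyl 3-[2-(trimethylsilyl)ethyl] 2-[(3R)-1-oxooctan-3-yl]malonate F9. Pinnick oxidation gives the acid F10, and allyl bromide with KHCO3 gives the allyl ester F11. TBAF removes only the silylethyl ester to give the half-ester 2-[(3R)-1-(allyloxy)-1-oxooctan-3-yl]-3-(tert-butoxy)-3-oxopropanoic acid F12. Its magnesium salt (Mg(OEt)2) is acylated by imidazolide 15 with decarboxylation (Masamune–Brooks), which gives 21 directly and bypasses 17, 19 and 20.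

3. Step 8. Acid 13 is a vinylogous malonic half-acid and may lose CO2 before or during activation, and its imidazolide may enolise instead of acylating the malonate.
Fallback (the β-keto ester is in place before the pyranone is made, so no free acid is needed): it sets out from 8 and 6 and returns at 17. The dianion of tert-butyl acetoacetate (NaH, n-BuLi) is alkylated with 8 to tert-butyl 7-methyl-3-oxooct-6-enoate F13. The dianion of F13 is acylated at C4 with N-methoxy-N-methylacetamide to tert-butyl 4-acetyl-7-methyl-3-oxooct-6-enoate F14. The trianion of F14 (LDA, 3 equiv, THF, −78 °C) is acylated at its terminal methyl by 6 to tert-butyl (8R,9S)-9-[(tert-butyldimethylsilyl)oxy]-8-methyl-4-(3-methylbut-2-en-1-yl)-3,5,7-trioxodecanoate F15. Aqueous HF in MeCN then removes the silyl group and closes the dihydropyranone on the C5 ketone, giving 17.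

**Further compounds**

F1 | step 12 | 1,3-dimethoxy-2-(3-methylbut-2-en-1-yl)benzene | COc1cccc(OC)c1CC=C(C)C
F2 | step 12 | 3,5-dimethoxy-4-(3-methylbut-2-en-1-yl)phenol | COc1cc(O)cc(OC)c1CC=C(C)C
F3 | step 12 | (4R)-5,7-dimethoxy-6-(3-methylbut-2-en-1-yl)-4-pentylchroman-2-ol (anomer mixture) | CCCCC[C@@H]1CC(O)Oc2cc(OC)c(CC=C(C)C)c(OC)c12
F4 | step 12 | (4R)-5,7-dimethoxy-6-(3-methylbut-2-en-1-yl)-4-pentylchroman-2-one | CCCCC[C@@H]1CC(=O)Oc2cc(OC)c(CC=C(C)C)c(OC)c12
F5 | step 12 | (4R)-5,7-dimethoxy-8-[(E)-2-methylbut-2-enoyl]-6-(3-methylbut-2-en-1-yl)-4-pentylchroman-2-one | CCCCC[C@@H]1CC(=O)Oc2c(C(=O)/C(C)=C/C)c(OC)c(CC=C(C)C)c(OC)c12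
F6 | step 12 | (4R)-7-hydroxy-5-methoxy-8-[(E)-2-methylbut-2-enoyl]-6-(3-methylbut-2-en-1-yl)-4-pentylchroman-2-one | CCCCC[C@@H]1CC(=O)Oc2c(C(=O)/C(C)=C/C)c(O)c(CC=C(C)C)c(OC)c12
F7 | step 12 | lactone of acid 25 through its 5-hydroxyl: (2S,3R)-cis-2,3-dimethylchroman-4-one fused to the (R)-4-pentyl-3,4-dihydrocoumarin ring, 7-OMe, 8-prenyl (target numbering) | CCCCC[C@@H]1CC(=O)Oc2c1c(OC)c(CC=C(C)C)c1O[C@@H](C)[C@@H](C)C(=O)c21
F8 | step 9 | tert-butyl 2-(trimethylsilyl)ethyl malonate | CC(C)(C)OC(=O)CC(=O)OCC[Si](C)(C)C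
F9 | step 9 | 1-tert-butyl 3-[2-(trimethylsilyl)ethyl] 2-[(3R)-1-oxooctan-3-yl]malonate | CCCCC[C@H](CC=O)C(C(=O)OC(C)(C)C)C(=O)OCC[Si](C)(C)C
F10 | step 9 | (3R)-3-{1-(tert-butoxy)-1,3-dioxo-3-[2-(trimethylsilyl)ethoxy]propan-2-yl}octanoic acid | CCCCC[C@H](CC(=O)O)C(C(=O)OC(C)(C)C)C(=O)OCC[Si](C)(C)C
F11 | step 9 | 1-tert-butyl 3-[2-(trimethylsilyl)ethyl] 2-[(3R)-1-(allyloxy)-1-oxooctan-3-yl]malonate | CCCCC[C@H](CC(=O)OCC=C)C(C(=O)OC(C)(C)C)C(=O)OCC[Si](C)(C)C
F12 | step 9 | 2-[(3R)-1-(allyloxy)-1-oxooctan-3-yl]-3-(tert-butoxy)-3-oxopropanoic acid | CCCCC[C@H](CC(=O)OCC=C)C(C(=O)OC(C)(C)C)C(=O)O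
F13 | step 8 | tert-butyl 7-methyl-3-oxooct-6-enoate | CC(C)=CCCC(=O)CC(=O)OC(C)(C)C
F14 | step 8 | tert-butyl 4-acetyl-7-methyl-3-oxooct-6-enoate | CC(=O)C(CC=C(C)C)C(=O)CC(=O)OC(C)(C)C
F15 | step 8 | tert-butyl (8R,9S)-9-[(tert-butyldimethylsilyl)oxy]-8-methyl-4-(3-methylbut-2-en-1-yl)-3,5,7-trioxodecanoate | CC(C)(C)OC(=O)CC(=O)C(CC=C(C)C)C(=O)CC(=O)[C@H](C)[C@H](C)O[Si](C)(C)C(C)(C)C
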